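**Plan**

1. Retrosynthesis: the C3–H stereocentre goes back to an achiral allyl enol carbonate of the isoflavone, and the C3–C1' bond is cut into 3-iodochromone 20 and ring B boronate 16.
2. Ring B is cut at C1'–C6' (electrocyclisation of an alkenylcyclobutenone), then at C2'–C3' and C5'–CMe2 (two carbonyl additions to dimethyl squarate). This is possible because the contiguous oxygens on C2', C3', C4' and the tertiary alkyl group on C5' of ring B map onto a squarate-derived cyclobutenone (C3'–C6') plus an α-alkoxyvinyl unit (C1'–C2').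
3. Forward: prenyl Grignard and 1-tert-butoxyvinyllithium additions give cyclobutenone 9, heating closes ring B (step 4), the surplus C6' hydroxyl is removed through its triflate, and C1' is iodinated and borylated.
4. Ring A is bought as 2,4-dihydroxyacetophenone, ring C is closed by iodine-mediated cyclisation of its enaminone, and the halves are joined by Suzuki–Miyaura coupling.
5. The only stereocentre (C3, S) is set in the penultimate step by ligand-controlled palladium-catalysed decarboxylative protonation; mild acid then frees the three phenols.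

Key step: step 4

Remark: primed locants refer to ring B (C1' is bonded to C3), and Ar = 2-tert-butoxy-4-methoxy-3-(methoxymethoxy)-5-(2-methylbut-3-en-2-yl)phenyl.
Assumption: one enantiomer of the PHOX ligand is taken to deliver the 3S ketone in step 14; a calibration run settles which.

**Route**

Step 1
Reactants: 1 dimethyl squarate; 2 prenyl chloride
Product: 4 rac-4-hydroxy-2,3-dimethoxy-4-(2-methylbut-3-en-2-yl)cyclobut-2-en-1-one, via prenylmagnesium chloride 3 (not isolated)
Conditions: 2, Mg turnings, THF, 0 °C; then 1, THF, −78 °C; aq. NH4Cl, −78 °C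
Reagents that add atoms: none
Why: Grignard formation and 1,2-addition to one squarate carbonyl, the allylic reagent reacting through its γ-carbon in a six-membered cyclic (SE2′) transition state so that the 1,1-dimethylallyl carbinol results, while the magnesium alkoxide shields the second carbonyl; the new stereocentre is racemic and disappears in step 2.

Step 2
Reactants: 4 rac-4-hydroxy-2,3-dimethoxy-4-(2-methylbut-3-en-2-yl)cyclobut-2-en-1-one
Product: 5 3-methoxy-4-(2-methylbut-3-en-2-yl)cyclobut-3-ene-1,2-dione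
Conditions: conc. HCl (cat.), CH2Cl2, rt
Reagents that add atoms: water, O
Why: Acid ionises the tertiary hydroxyl to a methoxy-stabilised cyclobutenyl cation, water re-adds at the oxocarbenium carbon and methanol is expelled, which is the standard rearrangement of squarate 1,2-adducts to 3-alkyl-4-alkoxycyclobutenediones.

Step 3
Reactants: 5 3-methoxy-4-(2-methylbut-3-en-2-yl)cyclobut-3-ene-1,2-dione; 6 tert-butyl vinyl ether
Product: 9 rac-4-(1-tert-butoxyvinyl)-3-methoxy-4-(methoxymethoxy)-2-(2-methylbut-3-en-2-yl)cyclobut-2-en-1-one, via 1-tert-butoxyvinyllithium 7 (not isolated), via lithium alkoxide 8 (not isolated)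
Conditions: 6 (excess), t-BuLi, THF, −78 → 0 °C; then 5, THF, −78 °C; then MOMCl, DMPU, −78 → −20 °C; aq. NaHCO3
Reagents that add atoms: chloromethyl methyl ether (MOMCl), COCCl
Why: α-Deprotonation of the alkyl vinyl ether gives the α-alkoxyvinyllithium, which adds 1,2 to the carbonyl next to the methoxy-bearing carbon because the other carbonyl is a vinylogous ester and is shielded by the tertiary alkyl group, and the tertiary lithium alkoxide is then O-alkylated by the reactive α-chloro ether (Williamson-type); the stereocentre formed is racemic and is erased in step 4.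

Step 4
Reactants: 9 rac-4-(1-tert-butoxyvinyl)-3-methoxy-4-(methoxymethoxy)-2-(2-methylbut-3-en-2-yl)cyclobut-2-en-1-one
Product: 12 5-tert-butoxy-3-methoxy-4-(methoxymethoxy)-2-(2-methylbut-3-en-2-yl)phenol, via dienylketene 10 (not isolated), via cyclohexadienone 11 (not isolated)
Conditions: toluene (degassed, 0.02 M, base-washed glassware), 110 °C
Reagents that add atoms: none
Why: Heating opens the cyclobutenone by a four-electron conrotatory electrocyclic cleavage of the C1–C4 bond to the (Z)-dienylketene 10, whose ketene carbon and enol ether CH2 terminus join in a six-electron disrotatory electrocyclisation, and the cyclohexa-2,4-dienone 11 then enolises to phenol 12. The closest known reaction type is the Moore rearrangement of 4-alkenyl-4-alkoxycyclobutenones to protected hydroquinones. Ring B is closed by this six-electron electrocyclisation of a hexatriene in which all six termini and inner atoms end in the six-membered ring, the single new ring bond being C1'–C6'; the four squarate carbons become C3'–C6' and the vinyl unit becomes C1'–C2'. No stereocentre is created, and the one at C4 of 9 is lost as that carbon becomes aromatic. The step needs the alkenyl group to rotate inward towards the ketene, which the outward preference of the C4 oxygen donor (the methoxymethoxy group) secures, and the order of substituents around ring B is already fixed by the order of the two carbonyl additions. The quaternary 1,1-dimethylallyl group cannot reach the ketene carbon in an unstrained geometry, so interception of the ketene by that alkene is not expected.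

Step 5
Reactants: 12 5-tert-butoxy-3-methoxy-4-(methoxymethoxy)-2-(2-methylbut-3-en-2-yl)phenol
Product: 13 5-tert-butoxy-3-methoxy-4-(methoxymethoxy)-2-(2-methylbut-3-en-2-yl)phenyl trifluoromethanesulfonate
Conditions: Tf2O, pyridine, CH2Cl2, 0 °C
Reagents that add atoms: triflic anhydride, O=S(=O)(OS(=O)(=O)C(F)(F)F)C(F)(F)F
Why: O-Sulfonylation of the only free phenol (aryl triflate formation), done on crude 12 under basic conditions because a phenol ortho to a 1,1-dimethylallyl group tends to cyclise onto the alkene under acid.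

Step 6
Reactants: 13 5-tert-butoxy-3-methoxy-4-(methoxymethoxy)-2-(2-methylbut-3-en-2-yl)phenyl trifluoromethanesulfonate
Product: 14 1-tert-butoxy-3-methoxy-2-(methoxymethoxy)-4-(2-methylbut-3-en-2-yl)benzene
Conditions: Pd(OAc)2 (cat.), dppf, HCO2H, Et3N, DMF, 80 °C
Reagents that add atoms: none
Why: Palladium-catalysed formate reduction of an aryl triflate (oxidative addition of zerovalent palladium, formate exchange, loss of CO2, C–H reductive elimination); the quaternary allylic carbon has no hydrogen for alkene migration, and a four-membered carbopalladation onto the vinyl group is too strained to compete with hydride transfer.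

Step 7
Reactants: 14 1-tert-butoxy-3-methoxy-2-(methoxymethoxy)-4-(2-methylbut-3-en-2-yl)benzene
Product: 15 2-tert-butoxy-1-iodo-4-methoxy-3-(methoxymethoxy)-5-(2-methylbut-3-en-2-yl)benzene
Conditions: NIS, TFA (10 mol %), MeCN, 0 °C → rt
Reagents that add atoms: N-iodosuccinimide, O=C1CCC(=O)N1I
Why: Electrophilic aromatic iodination goes to C1', which is para to the C4' methoxy and ortho to the C2' tert-butoxy group, whereas C6' is meta to both and buried beside the quaternary carbon; the electron-rich arene should react well before the hindered monosubstituted alkene.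

Step 8
Reactants: 15 2-tert-butoxy-1-iodo-4-methoxy-3-(methoxymethoxy)-5-(2-methylbut-3-en-2-yl)benzene
Product: 16 2-Ar-4,4,5,5-tetramethyl-1,3,2-dioxaborolane (Ar as defined above)
Conditions: B2pin2, PdCl2(dppf) (cat.), KOAc, 1,4-dioxane, 85 °C
Reagents that add atoms: bis(pinacolato)diboron, CC1(C)OB(OC1(C)C)B1OC(C)(C)C(C)(C)O1
Why: Miyaura borylation of an aryl iodide, which tolerates the acetal, the tert-butyl ether and the remote alkene (meta to the C–I bond, so no Heck pathway is available).

Step 9
Reactants: 17 2,4-dihydroxyacetophenone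
Product: 18 1-[2-hydroxy-4-(methoxymethoxy)phenyl]ethanone
Conditions: MOMCl, K2CO3, acetone, 0 °C → rt
Reagents that add atoms: chloromethyl methyl ether (MOMCl), COCCl
Why: Williamson-type alkylation that is selective for the 4-hydroxyl because the 2-hydroxyl is tied up in a hydrogen bond to the acetyl carbonyl.

Step 10
Reactants: 18 1-[2-hydroxy-4-(methoxymethoxy)phenyl]ethanone
Product: 19 (E)-3-(dimethylamino)-1-[2-hydroxy-4-(methoxymethoxy)phenyl]prop-2-en-1-one
Conditions: DMF-DMA, toluene, 95 °C
Reagents that add atoms: N,N-dimethylformamide dimethyl acetal, COC(OC)N(C)C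
Why: Condensation of the methyl ketone with the amide acetal gives the E-enaminone with loss of methanol, the standard entry to chromones from 2-hydroxyacetophenones.

Step 11
Reactants: 19 (E)-3-(dimethylamino)-1-[2-hydroxy-4-(methoxymethoxy)phenyl]prop-2-en-1-one
Product: 20 3-iodo-7-(methoxymethoxy)-4H-chromen-4-one
Conditions: I2, CHCl3, rt; aq. Na2S2O3
Reagents that add atoms: iodine, II
Why: Iodine-mediated cyclisation of an o-hydroxyaryl enaminone: α-iodination, attack of the phenol oxygen on the iminium carbon (closing ring C at O1–C2) and loss of dimethylamine give the 3-iodochromone.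

Step 12
Reactants: 16 2-Ar-4,4,5,5-tetramethyl-1,3,2-dioxaborolane; 20 3-iodo-7-(methoxymethoxy)-4H-chromen-4-one
Product: 21 3-Ar-7-(methoxymethoxy)-4H-chromen-4-one
Conditions: Pd(OAc)2 (cat.), SPhos, K3PO4, THF/H2O (10:1), 45 °C
Reagents that add atoms: none
Why: Suzuki–Miyaura coupling of a 3-iodochromone with an arylboronate, the usual isoflavone construction, here with a biarylphosphine ligand to accommodate the ortho tert-butoxy group and a mild temperature to spare the base-sensitive pyranone.

Step 13
Reactants: 21 3-Ar-7-(methoxymethoxy)-4H-chromen-4-one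
Product: 23 allyl 3-Ar-7-(methoxymethoxy)-2H-chromen-4-yl carbonate, via lithium enolate 22 (not isolated)
Conditions: LiBH(s-Bu)3, THF, −78 °C; then allyl chloroformate, −78 → 0 °C
Reagents that add atoms: allyl chloroformate, C=CCOC(=O)Cl
Why: Conjugate (1,4) hydride addition of the bulky borohydride at C2 of the chromone gives the lithium enolate, which the chloroformate acylates on oxygen to the allyl enol carbonate; C3 is still sp2, so no stereocentre is involved.

Step 14
Reactants: 23 allyl 3-Ar-7-(methoxymethoxy)-2H-chromen-4-yl carbonate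
Product: 24 (3S)-3-Ar-7-(methoxymethoxy)chroman-4-one
Conditions: Pd2(dba)3 (5 mol %), t-Bu-PHOX (12.5 mol %, used as whichever enantiomer delivers (3S)-24), Meldrum's acid (2.5 equiv), 1,4-dioxane, 22 °C
Reagents that add atoms: none
Why: Enantioselective decarboxylative protonation: zerovalent palladium ionises the allyl carbonate, CO2 is lost, and the enolate paired with the chiral PHOX–allylpalladium cation is protonated at C3 on one face by Meldrum's acid, which also takes up the allyl group; the ligand sets the C3 configuration, the ortho-substituted ring B should help facial discrimination, and the neutral conditions should not enolise the product.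

Step 15
Reactants: 24 (3S)-3-Ar-7-(methoxymethoxy)chroman-4-one
Product: 25 (3S)-3-[2,3-dihydroxy-4-methoxy-5-(2-methylbut-3-en-2-yl)phenyl]-7-hydroxychroman-4-one (CNP0134633.1)
Conditions: TFA/CH2Cl2/H2O (20:78:2), 0 °C → rt, short reaction time; NaHCO3 work-up
Reagents that add atoms: none
Why: Acidolysis in which the two methoxymethyl acetals hydrolyse and the aryl tert-butyl ether loses isobutene, under dilute acid at low temperature where enolisation at C3 should be slow; no phenol is freed next to the 1,1-dimethylallyl group (its neighbours are OMe and H), so cyclisation onto the alkene is not expected.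

**Compound list**

1 | dimethyl squarate (3,4-dimethoxycyclobut-3-ene-1,2-dione) | COC1=C(OC)C(=O)C1=O | starting material
2 | prenyl chloride (1-chloro-3-methylbut-2-ene) | CC(C)=CCCl | starting material
3 | prenylmagnesium chloride | CC(C)=CC[Mg]Cl | intermediate
4 | rac-4-hydroxy-2,3-dimethoxy-4-(2-methylbut-3-en-2-yl)cyclobut-2-en-1-one | C=CC(C)(C)C1(O)C(OC)=C(OC)C1=O | intermediate
5 | 3-methoxy-4-(2-methylbut-3-en-2-yl)cyclobut-3-ene-1,2-dione | C=CC(C)(C)C1=C(OC)C(=O)C1=O | intermediate
6 | tert-butyl vinyl ether | C=COC(C)(C)C | starting material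
7 | 1-tert-butoxyvinyllithium | [Li]C(=C)OC(C)(C)C | intermediate
8 | lithium rac-1-(1-tert-butoxyvinyl)-2-methoxy-3-(2-methylbut-3-en-2-yl)-4-oxocyclobut-2-en-1-olate | C=CC(C)(C)C1=C(OC)C([O-])(C(=C)OC(C)(C)C)C1=O.[Li+] | intermediate
9 | rac-4-(1-tert-butoxyvinyl)-3-methoxy-4-(methoxymethoxy)-2-(2-methylbut-3-en-2-yl)cyclobut-2-en-1-one | C=CC(C)(C)C1=C(OC)C(OCOC)(C(=C)OC(C)(C)C)C1=O | intermediate
10 | (3Z)-5-tert-butoxy-3-methoxy-4-(methoxymethoxy)-2-(2-methylbut-3-en-2-yl)hexa-1,3,5-trien-1-one (dienylketene) | O=C=C(C(C)(C)C=C)/C(OC)=C(\C(=C)OC(C)(C)C)OCOC | intermediate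
11 | 5-tert-butoxy-3-methoxy-4-(methoxymethoxy)-2-(2-methylbut-3-en-2-yl)cyclohexa-2,4-dien-1-one | O=C1CC(OC(C)(C)C)=C(OCOC)C(OC)=C1C(C)(C)C=C | intermediate
12 | 5-tert-butoxy-3-methoxy-4-(methoxymethoxy)-2-(2-methylbut-3-en-2-yl)phenol | C=CC(C)(C)c1c(O)cc(OC(C)(C)C)c(OCOC)c1OC | intermediate
13 | 5-tert-butoxy-3-methoxy-4-(methoxymethoxy)-2-(2-methylbut-3-en-2-yl)phenyl trifluoromethanesulfonate | C=CC(C)(C)c1c(OS(=O)(=O)C(F)(F)F)cc(OC(C)(C)C)c(OCOC)c1OC | intermediate
14 | 1-tert-butoxy-3-methoxy-2-(methoxymethoxy)-4-(2-methylbut-3-en-2-yl)benzene | C=CC(C)(C)c1ccc(OC(C)(C)C)c(OCOC)c1OC | intermediate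
15 | 2-tert-butoxy-1-iodo-4-methoxy-3-(methoxymethoxy)-5-(2-methylbut-3-en-2-yl)benzene | C=CC(C)(C)c1cc(I)c(OC(C)(C)C)c(OCOC)c1OC | intermediate
16 | 2-[2-tert-butoxy-4-methoxy-3-(methoxymethoxy)-5-(2-methylbut-3-en-2-yl)phenyl]-4,4,5,5-tetramethyl-1,3,2-dioxaborolane | C=CC(C)(C)c1cc(B2OC(C)(C)C(C)(C)O2)c(OC(C)(C)C)c(OCOC)c1OC | intermediate
17 | 2,4-dihydroxyacetophenone | CC(=O)c1ccc(O)cc1O | starting material
18 | 1-[2-hydroxy-4-(methoxymethoxy)phenyl]ethanone | CC(=O)c1ccc(OCOC)cc1O | intermediate
19 | (E)-3-(dimethylamino)-1-[2-hydroxy-4-(methoxymethoxy)phenyl]prop-2-en-1-one | CN(C)/C=C/C(=O)c1ccc(OCOC)cc1O | intermediate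
20 | 3-iodo-7-(methoxymethoxy)-4H-chromen-4-one | O=c1c(I)coc2cc(OCOC)ccc12 | intermediate
21 | 3-[2-tert-butoxy-4-methoxy-3-(methoxymethoxy)-5-(2-methylbut-3-en-2-yl)phenyl]-7-(methoxymethoxy)-4H-chromen-4-one | C=CC(C)(C)c1cc(-c2coc3cc(OCOC)ccc3c2=O)c(OC(C)(C)C)c(OCOC)c1OC | intermediate
22 | lithium 3-[2-tert-butoxy-4-methoxy-3-(methoxymethoxy)-5-(2-methylbut-3-en-2-yl)phenyl]-7-(methoxymethoxy)-2H-chromen-4-olate | C=CC(C)(C)c1cc(C2=C([O-])c3ccc(OCOC)cc3OC2)c(OC(C)(C)C)c(OCOC)c1OC.[Li+] | intermediate
23 | allyl 3-[2-tert-butoxy-4-methoxy-3-(methoxymethoxy)-5-(2-methylbut-3-en-2-yl)phenyl]-7-(methoxymethoxy)-2H-chromen-4-yl carbonate | C=CCOC(=O)OC1=C(c2cc(C(C)(C)C=C)c(OC)c(OCOC)c2OC(C)(C)C)COc2cc(OCOC)ccc21 | intermediate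
24 | (3S)-3-[2-tert-butoxy-4-methoxy-3-(methoxymethoxy)-5-(2-methylbut-3-en-2-yl)phenyl]-7-(methoxymethoxy)chroman-4-one | C=CC(C)(C)c1cc([C@H]2COc3cc(OCOC)ccc3C2=O)c(OC(C)(C)C)c(OCOC)c1OC | intermediate
25 | (3S)-3-[2,3-dihydroxy-4-methoxy-5-(2-methylbut-3-en-2-yl)phenyl]-7-hydroxychroman-4-one | C=CC(C)(C)c1cc([C@H]2COc3cc(O)ccc3C2=O)c(O)c(O)c1OC | target

**Count and risks**

Total step count: 15. Longest linear sequence: 12 steps (steps 1–8 and 12–15); the chromone branch (steps 9–11) adds three.

Steps most likely to fail: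

Step 3. Metalation of the bulky vinyl ether may be incomplete, and O-alkylation of the hindered tertiary lithium alkoxide may be slow enough that the alkoxide fragments or ring-opens on warming. The fallback sets out from 5 and comes back to the route at 13; it replaces alkylation of the alkoxide by low-temperature silylation and moves the methoxymethyl group onto a phenol later. Alkoxide 8 is generated as in step 3 and silylated at −78 °C with TESOTf to give the 4-(triethylsilyloxy)cyclobutenone F1. Heating F1 in toluene at 110 °C should lead through the silyloxy dienylketene F2 and the silyloxy cyclohexadienone F3 to the silyloxyphenol F4. Tf2O and pyridine should convert this into the silyloxy aryl triflate F5, HF·pyridine buffered with pyridine should free the C3' oxygen to give the hydroxy triflate F6, and MOMCl with iPr2NEt should then give 13.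

Step 14. Facial discrimination in the protonation of the palladium enolate may be insufficient, or adventitious acid may cause racemic background protonation. The fallback sets out from 21 and comes back at 24; it sets C3 by dynamic kinetic resolution instead of protonation. Asymmetric transfer hydrogenation with RuCl[(S,S)-TsDPEN](p-cymene) (or its enantiomer, whichever leads to the 3S,4S alcohol) and HCO2H/Et3N should first reduce the chromone double bond to the racemic isoflavanone F7. F7 epimerises at C3 under the amine-buffered conditions while one enantiomer is reduced faster at the carbonyl, which should give the cis-(3S,4S)-isoflavan-4-ol F8. Oxidation with Dess–Martin periodinane and NaHCO3 in CH2Cl2 at 0 °C should return ketone 24 without touching C3.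

Step 15. Acid-promoted enolisation at C3 may erode the enantiomeric purity, and the freed C2' phenol may form a hemiketal with the C4 carbonyl and dehydrate. The fallback sets out from 21 and comes back at 25; it moves the acid step in front of the stereocentre and ends with fluoride. TFA/CH2Cl2/H2O on the achiral isoflavone should give the trihydroxyisoflavone F9, and TBSCl with imidazole in DMF the tris(tert-butyldimethylsilyl) ether F10. LiBH(s-Bu)3 at −78 °C should give the lithium enolate F11, trapped with allyl chloroformate as the silylated allyl enol carbonate F12. Pd2(dba)3, the appropriate t-Bu-PHOX enantiomer and Meldrum's acid should give the silylated (S)-isoflavanone F13, and HF·pyridine buffered with pyridine in THF at 0 °C should give 25.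

**Further compounds**

F1 | step 3 | rac-4-(1-tert-butoxyvinyl)-3-methoxy-2-(2-methylbut-3-en-2-yl)-4-(triethylsilyloxy)cyclobut-2-en-1-one | C=CC(C)(C)C1=C(OC)C(O[Si](CC)(CC)CC)(C(=C)OC(C)(C)C)C1=O
F2 | step 3 | (3Z)-5-tert-butoxy-3-methoxy-2-(2-methylbut-3-en-2-yl)-4-(triethylsilyloxy)hexa-1,3,5-trien-1-one | O=C=C(C(C)(C)C=C)/C(OC)=C(\C(=C)OC(C)(C)C)O[Si](CC)(CC)CC
F3 | step 3 | 5-tert-butoxy-3-methoxy-2-(2-methylbut-3-en-2-yl)-4-(triethylsilyloxy)cyclohexa-2,4-dien-1-one | O=C1CC(OC(C)(C)C)=C(O[Si](CC)(CC)CC)C(OC)=C1C(C)(C)C=C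
F4 | step 3 | 5-tert-butoxy-3-methoxy-2-(2-methylbut-3-en-2-yl)-4-(triethylsilyloxy)phenol | C=CC(C)(C)c1c(O)cc(OC(C)(C)C)c(O[Si](CC)(CC)CC)c1OC
F5 | step 3 | 5-tert-butoxy-3-methoxy-2-(2-methylbut-3-en-2-yl)-4-(triethylsilyloxy)phenyl trifluoromethanesulfonate | C=CC(C)(C)c1c(OS(=O)(=O)C(F)(F)F)cc(OC(C)(C)C)c(O[Si](CC)(CC)CC)c1OC
F6 | step 3 | 5-tert-butoxy-4-hydroxy-3-methoxy-2-(2-methylbut-3-en-2-yl)phenyl trifluoromethanesulfonate | C=CC(C)(C)c1c(OS(=O)(=O)C(F)(F)F)cc(OC(C)(C)C)c(O)c1OC
F7 | step 14 | rac-3-[2-tert-butoxy-4-methoxy-3-(methoxymethoxy)-5-(2-methylbut-3-en-2-yl)phenyl]-7-(methoxymethoxy)chroman-4-one | C=CC(C)(C)c1cc(C2COc3cc(OCOC)ccc3C2=O)c(OC(C)(C)C)c(OCOC)c1OC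
F8 | step 14 | (3S,4S)-3-[2-tert-butoxy-4-methoxy-3-(methoxymethoxy)-5-(2-methylbut-3-en-2-yl)phenyl]-7-(methoxymethoxy)chroman-4-ol (cis) | C=CC(C)(C)c1cc([C@H]2COc3cc(OCOC)ccc3[C@H]2O)c(OC(C)(C)C)c(OCOC)c1OC
F9 | step 15 | 3-[2,3-dihydroxy-4-methoxy-5-(2-methylbut-3-en-2-yl)phenyl]-7-hydroxy-4H-chromen-4-one | C=CC(C)(C)c1cc(-c2coc3cc(O)ccc3c2=O)c(O)c(O)c1OC
F10 | step 15 | 3-[2,3-bis(tert-butyldimethylsilyloxy)-4-methoxy-5-(2-methylbut-3-en-2-yl)phenyl]-7-(tert-butyldimethylsilyloxy)-4H-chromen-4-one | C=CC(C)(C)c1cc(-c2coc3cc(O[Si](C)(C)C(C)(C)C)ccc3c2=O)c(O[Si](C)(C)C(C)(C)C)c(O[Si](C)(C)C(C)(C)C)c1OC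
F11 | step 15 | lithium 3-[2,3-bis(tert-butyldimethylsilyloxy)-4-methoxy-5-(2-methylbut-3-en-2-yl)phenyl]-7-(tert-butyldimethylsilyloxy)-2H-chromen-4-olate | C=CC(C)(C)c1cc(C2=C([O-])c3ccc(O[Si](C)(C)C(C)(C)C)cc3OC2)c(O[Si](C)(C)C(C)(C)C)c(O[Si](C)(C)C(C)(C)C)c1OC.[Li+]
F12 | step 15 | allyl 3-[2,3-bis(tert-butyldimethylsilyloxy)-4-methoxy-5-(2-methylbut-3-en-2-yl)phenyl]-7-(tert-butyldimethylsilyloxy)-2H-chromen-4-yl carbonate | C=CCOC(=O)OC1=C(c2cc(C(C)(C)C=C)c(OC)c(O[Si](C)(C)C(C)(C)C)c2O[Si](C)(C)C(C)(C)C)COc2cc(O[Si](C)(C)C(C)(C)C)ccc21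
F13 | step 15 | (3S)-3-[2,3-bis(tert-butyldimethylsilyloxy)-4-methoxy-5-(2-methylbut-3-en-2-yl)phenyl]-7-(tert-butyldimethylsilyloxy)chroman-4-one | C=CC(C)(C)c1cc([C@H]2COc3cc(O[Si](C)(C)C(C)(C)C)ccc3C2=O)c(O[Si](C)(C)C(C)(C)C)c(O[Si](C)(C)C(C)(C)C)c1OC
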